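**Plan**
1. The four phenols are masked as MOM ethers. Both C–C bonds at the ketone carbon (chromene C8–C(=O) and C(=O)–C1 of the prenylated ring A) are then cut together, the carbonyl carbon leaving as carbon monoxide.
2. This works because the carbonyl carbon bridges two complete arenes: chromene C8 (between C7–O and the O1-bearing C8a) and ring-A C1 (next to the prenylated C2). C8 becomes an aryl iodide and ring-A C1 an aryl boronate, so the prenyl alkene stays on the boron partner.
3. The iodochromene is cut at O1–C2 and C4–C4a (aryl propargyl ether rearrangement) back to phloroglucinol. The boronate is cut at C–B and at the ring–prenyl bond (reverse-prenyl ether Claisen) back to 5-bromoresorcinol.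
4. Forward: the pyran ring is closed on the iodinated phloroglucinol piece (steps 1–4), the prenylated boronate is built separately (steps 5–10), the arenes are joined through CO (step 11) and the MOM groups are removed (step 12).
5. Stereochemistry: none has to be set.

Key step: step 11

Remark: the target has no stereocentre and no stereogenic double bond, so it is one achiral compound and the route needs no asymmetric step.

**Route**

Step 1
Reactants: 1 phloroglucinol
Product: 2 3,5-bis(methoxymethoxy)phenol
Conditions: MOMCl (2.0 equiv), i-Pr2NEt, THF, 0 °C to rt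
Reagents that add atoms: chloromethyl methyl ether, COCCl
Why: Williamson-type O-alkylation with a chloromethyl ether; the three hydroxyls of 1 are equivalent, so only the degree of alkylation has to be controlled, which the stoichiometry and chromatographic recycling of mono- and tris-ether should achieve.

Step 2
Reactants: 2 3,5-bis(methoxymethoxy)phenol
Product: 3 2-iodo-3,5-bis(methoxymethoxy)phenol
Conditions: NIS (1.0 equiv), CH2Cl2, −40 to 0 °C
Reagents that add atoms: N-iodosuccinimide, O=C1CCC(=O)N1I
Why: Electrophilic aromatic iodination directed by the free phenol; the two equivalent carbons ortho to OH are less shielded than the carbon between the two MOM ethers and neutral NIS spares the acetals, so the 2-iodo isomer should predominate and any 4-iodo isomer is removed by chromatography.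

Step 3
Reactants: 3 2-iodo-3,5-bis(methoxymethoxy)phenol; 4 3-chloro-3-methylbut-1-yne
Product: 5 2-iodo-1,5-bis(methoxymethoxy)-3-[(2-methylbut-3-yn-2-yl)oxy]benzene
Conditions: DBU, CuCl2·2H2O (cat.), MeCN, 0 °C to rt
Reagents that add atoms: none
Why: Copper-catalysed O-propargylation of a phenol with a tertiary propargylic chloride, which tolerates ortho-substituted phenols and runs at a temperature where the aryl iodide and the MOM ethers are inert.

Step 4
Reactants: 5 2-iodo-1,5-bis(methoxymethoxy)-3-[(2-methylbut-3-yn-2-yl)oxy]benzene
Product: 8 8-iodo-5,7-bis(methoxymethoxy)-2,2-dimethyl-2H-chromene, via ortho-allenylphenol 6 (not isolated), via ortho-quinone methide 7 (not isolated)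
Conditions: o-xylene, 140 °C
Reagents that add atoms: none
Why: Thermal aryl propargyl ether rearrangement to a 2H-chromene: the propargyl Claisen shift can only go to the single free ortho carbon because iodine blocks the other, enolisation gives 6, a [1,5]-hydrogen shift gives 7 and 6π oxa-electrocyclisation closes the pyran ring with iodine necessarily at C8.

Step 5
Reactants: 9 5-bromoresorcinol
Product: 10 3-bromo-5-(methoxymethoxy)phenol
Conditions: MOMCl (1.0 equiv), i-Pr2NEt, CH2Cl2/THF, 0 °C to rt
Reagents that add atoms: chloromethyl methyl ether, COCCl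
Why: Mono-etherification (Williamson type) of a symmetrical resorcinol with one equivalent of reagent; the hydroxyls are equivalent, so the mono-ether only has to be separated from recyclable diol and bis-ether.

Step 6
Reactants: 10 3-bromo-5-(methoxymethoxy)phenol; 4 3-chloro-3-methylbut-1-yne
Product: 11 1-bromo-3-(methoxymethoxy)-5-[(2-methylbut-3-yn-2-yl)oxy]benzene
Conditions: DBU, CuCl2·2H2O (cat.), MeCN, 0 °C to rt
Reagents that add atoms: none
Why: The same copper-catalysed O-propargylation with the tertiary propargylic chloride, here on an unhindered phenol, with aryl bromide and MOM ether as spectators.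

Step 7
Reactants: 11 1-bromo-3-(methoxymethoxy)-5-[(2-methylbut-3-yn-2-yl)oxy]benzene
Product: 12 1-bromo-3-(methoxymethoxy)-5-[(2-methylbut-3-en-2-yl)oxy]benzene
Conditions: H2 (1 atm), Lindlar catalyst, quinoline, EtOAc, rt
Reagents that add atoms: none
Why: Lindlar semi-hydrogenation of the terminal alkyne to the vinyl group; the poisoned catalyst at room temperature should leave the aryl bromide alone and stop at the alkene when hydrogen uptake is monitored.

Step 8
Reactants: 12 1-bromo-3-(methoxymethoxy)-5-[(2-methylbut-3-en-2-yl)oxy]benzene
Product: 13 3-bromo-5-(methoxymethoxy)-2-(3-methylbut-2-en-1-yl)phenol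
Conditions: PhNEt2, 150 °C
Reagents that add atoms: none
Why: Aromatic Claisen rearrangement of a 1,1-dimethylallyl (reverse-prenyl) ether delivers a linear prenyl group to an ortho carbon; the carbon next to bromine and para to the MOM ether is favoured by both meta substituents (a meta donor directs away from itself, a meta halogen towards itself), and the amine solvent suppresses acid-induced loss of the allyl group and chroman formation.

Step 9
Reactants: 13 3-bromo-5-(methoxymethoxy)-2-(3-methylbut-2-en-1-yl)phenol
Product: 14 1-bromo-3,5-bis(methoxymethoxy)-2-(3-methylbut-2-en-1-yl)benzene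
Conditions: MOMCl, i-Pr2NEt, CH2Cl2, 0 to 40 °C
Reagents that add atoms: chloromethyl methyl ether, COCCl
Why: Williamson-type MOM etherification of the remaining phenol, so that no free hydroxyl interferes with borylation or the coupling and all four phenols carry the same acid-labile group.

Step 10
Reactants: 14 1-bromo-3,5-bis(methoxymethoxy)-2-(3-methylbut-2-en-1-yl)benzene
Product: 15 2-[3,5-bis(methoxymethoxy)-2-(3-methylbut-2-en-1-yl)phenyl]-4,4,5,5-tetramethyl-1,3,2-dioxaborolane
Conditions: B2pin2, Pd(dppf)Cl2 (cat.), KOAc, 1,4-dioxane, 90 °C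
Reagents that add atoms: bis(pinacolato)diboron, CC1(C)OB(OC1(C)C)B1OC(C)(C)C(C)(C)O1
Why: Miyaura borylation of a mono-ortho-substituted aryl bromide; acetate is too weak a base to trigger Suzuki homocoupling, and the arylpalladium could reach the neighbouring prenyl alkene only through a strained 4-exo or disfavoured 5-endo insertion.

Step 11
Reactants: 8 8-iodo-5,7-bis(methoxymethoxy)-2,2-dimethyl-2H-chromene; 15 2-[3,5-bis(methoxymethoxy)-2-(3-methylbut-2-en-1-yl)phenyl]-4,4,5,5-tetramethyl-1,3,2-dioxaborolane; 16 carbon monoxide
Product: 17 [3,5-bis(methoxymethoxy)-2-(3-methylbut-2-en-1-yl)phenyl][5,7-bis(methoxymethoxy)-2,2-dimethyl-2H-chromen-8-yl]methanone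
Conditions: CO (balloon, raised to a few bar if needed), PEPPSI-IPr (5 mol%), Cs2CO3, PhCl, H2O (5 equiv), 80 °C
Reagents that add atoms: none
Why: Pd(0)–NHC adds oxidatively to the C8–I bond of 8, CO inserts into the crowded aryl–Pd bond to give an aroylpalladium iodide, the hydroxide-activated boronate 15 transfers its aryl group, and acyl–aryl reductive elimination completes both bonds to the carbonyl carbon. The closest known reaction type is the carbonylative Suzuki–Miyaura coupling of di-ortho-substituted aryl iodides under bulky NHC–palladium catalysis, applied here to a pinacol boronate. No ring is closed and no stereocentre is created. The selectivity needed is carbonylative over direct biaryl coupling: the two oxygen substituents flanking C8 slow aryl transfer at the arylpalladium stage and make a tri-ortho-substituted biaryl hard to eliminate, CO insertion moves the metal one atom away from the congested ring, and the CO atmosphere keeps the acyl form populated. With the halide on the chromene and boron on ring A, the acylpalladium never lies next to the prenyl alkene, so a 5-exo acyl-Heck closure to an indanone is excluded, and the chromene C3=C4 bond cannot reach C8.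

Step 12
Reactants: 17 [3,5-bis(methoxymethoxy)-2-(3-methylbut-2-en-1-yl)phenyl][5,7-bis(methoxymethoxy)-2,2-dimethyl-2H-chromen-8-yl]methanone
Product: 18 [3,5-dihydroxy-2-(3-methylbut-2-en-1-yl)phenyl](5,7-dihydroxy-2,2-dimethyl-2H-chromen-8-yl)methanone (CNP0076744.0)
Conditions: HCl (ca. 1 M in MeOH), rt to 35 °C
Reagents that add atoms: none
Why: Acid-catalysed transacetalisation of the four MOM ethers to methanol; in dilute acid near room temperature the prenyl and chromene alkenes should survive, and the reaction is stopped once the last acetal has gone so that the prenyl group does not cyclise onto the neighbouring phenol.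

**Compound list**
1 | phloroglucinol | Oc1cc(O)cc(O)c1 | starting material
2 | 3,5-bis(methoxymethoxy)phenol | COCOc1cc(O)cc(OCOC)c1 | intermediate
3 | 2-iodo-3,5-bis(methoxymethoxy)phenol | COCOc1cc(O)c(I)c(OCOC)c1 | intermediate
4 | 3-chloro-3-methylbut-1-yne | C#CC(C)(C)Cl | starting material
5 | 2-iodo-1,5-bis(methoxymethoxy)-3-[(2-methylbut-3-yn-2-yl)oxy]benzene | COCOc1cc(OCOC)c(I)c(OC(C)(C)C#C)c1 | intermediate
6 | 2-iodo-3,5-bis(methoxymethoxy)-6-(3-methylbuta-1,2-dien-1-yl)phenol (not isolated) | COCOc1cc(OCOC)c(I)c(O)c1C=C=C(C)C | intermediate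
7 | 2-iodo-3,5-bis(methoxymethoxy)-6-(3-methylbut-2-en-1-ylidene)cyclohexa-2,4-dien-1-one (not isolated) | COCOC1=CC(OCOC)=C(I)C(=O)C1=CC=C(C)C | intermediate
8 | 8-iodo-5,7-bis(methoxymethoxy)-2,2-dimethyl-2H-chromene | COCOc1cc(OCOC)c2c(c1I)OC(C)(C)C=C2 | intermediate
9 | 5-bromoresorcinol | Oc1cc(O)cc(Br)c1 | starting material
10 | 3-bromo-5-(methoxymethoxy)phenol | COCOc1cc(O)cc(Br)c1 | intermediate
11 | 1-bromo-3-(methoxymethoxy)-5-[(2-methylbut-3-yn-2-yl)oxy]benzene | COCOc1cc(Br)cc(OC(C)(C)C#C)c1 | intermediate
12 | 1-bromo-3-(methoxymethoxy)-5-[(2-methylbut-3-en-2-yl)oxy]benzene | COCOc1cc(Br)cc(OC(C)(C)C=C)c1 | intermediate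
13 | 3-bromo-5-(methoxymethoxy)-2-(3-methylbut-2-en-1-yl)phenol | CC(C)=CCc1c(O)cc(OCOC)cc1Br | intermediate
14 | 1-bromo-3,5-bis(methoxymethoxy)-2-(3-methylbut-2-en-1-yl)benzene | CC(C)=CCc1c(OCOC)cc(OCOC)cc1Br | intermediate
15 | 2-[3,5-bis(methoxymethoxy)-2-(3-methylbut-2-en-1-yl)phenyl]-4,4,5,5-tetramethyl-1,3,2-dioxaborolane | CC(C)=CCc1c(OCOC)cc(OCOC)cc1B1OC(C)(C)C(C)(C)O1 | intermediate
16 | carbon monoxide | [C-]#[O+] | starting material
17 | [3,5-bis(methoxymethoxy)-2-(3-methylbut-2-en-1-yl)phenyl][5,7-bis(methoxymethoxy)-2,2-dimethyl-2H-chromen-8-yl]methanone | CC(C)=CCc1c(OCOC)cc(OCOC)cc1C(=O)c1c(OCOC)cc(OCOC)c2c1OC(C)(C)C=C2 | intermediate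
18 | [3,5-dihydroxy-2-(3-methylbut-2-en-1-yl)phenyl](5,7-dihydroxy-2,2-dimethyl-2H-chromen-8-yl)methanone | CC(C)=CCc1c(O)cc(O)cc1C(=O)c1c(O)cc(O)c2c1OC(C)(C)C=C2 | target

**Step count and risks**
Total: 12 steps. Longest linear sequence: 8 steps (steps 5–12, from 5-bromoresorcinol); the phloroglucinol branch is 4 steps before the union.

Step 11. Direct aryl–aryl coupling or protodeiodination may outrun CO insertion, or boron-to-palladium transfer from the ortho-substituted pinacol ester may be slow enough for hydroxide to intercept the acylpalladium. The fallback makes the two bonds to the carbonyl carbon one after the other by polar chemistry and sets out from 14 and 8. Bromine–lithium exchange on 14 (n-BuLi, THF, −78 °C) should give [3,5-bis(methoxymethoxy)-2-(3-methylbut-2-en-1-yl)phenyl]lithium F1, which is quenched with DMF to 3,5-bis(methoxymethoxy)-2-(3-methylbut-2-en-1-yl)benzaldehyde F2. Iodine–lithium exchange on 8 (n-BuLi, THF, −78 °C) should give [5,7-bis(methoxymethoxy)-2,2-dimethyl-2H-chromen-8-yl]lithium F3, which adds to F2 to give the racemic diarylmethanol [3,5-bis(methoxymethoxy)-2-(3-methylbut-2-en-1-yl)phenyl][5,7-bis(methoxymethoxy)-2,2-dimethyl-2H-chromen-8-yl]methanol F4. Oxidation of F4 with Dess–Martin periodinane (NaHCO3, CH2Cl2) removes the carbinol stereocentre and rejoins the route at 17.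

Step 2. Iodination may occur at the carbon between the two MOM ethers, or a second iodine may be introduced. The fallback places the halogen while the ring is still threefold symmetric and sets out from 1. Iodination of phloroglucinol (I2, NaHCO3, THF/H2O, 0 °C) should give 2-iodobenzene-1,3,5-triol F5. Treatment of F5 with two equivalents of MOMCl and i-Pr2NEt should etherify the unhindered hydroxyl para to iodine first and then one of the two equivalent flanking hydroxyls, rejoining the route at 3.

Step 8. The tertiary allylic ether may fragment back to the phenol before the sigmatropic shift, and some migration may go to the carbon between the two oxygens. The fallback uses a robust primary allyl ether and installs the gem-dimethyl terminus afterwards; it sets out from 10. O-allylation of 10 (allyl bromide, K2CO3, acetone, reflux) should give 1-(allyloxy)-3-bromo-5-(methoxymethoxy)benzene F6. Claisen rearrangement of F6 (PhNEt2, 190 °C), guided by the same substituent effects, should give 2-allyl-3-bromo-5-(methoxymethoxy)phenol F7. Cross-metathesis of F7 with 2-methyl-2-butene (Grubbs second-generation catalyst, CH2Cl2, 40 °C) converts the allyl into the prenyl group and rejoins the route at 13.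

**Further compounds**
F1 | step 11 | [3,5-bis(methoxymethoxy)-2-(3-methylbut-2-en-1-yl)phenyl]lithium | [Li]c1cc(OCOC)cc(OCOC)c1CC=C(C)C
F2 | step 11 | 3,5-bis(methoxymethoxy)-2-(3-methylbut-2-en-1-yl)benzaldehyde | CC(C)=CCc1c(OCOC)cc(OCOC)cc1C=O
F3 | step 11 | [5,7-bis(methoxymethoxy)-2,2-dimethyl-2H-chromen-8-yl]lithium | [Li]c1c(OCOC)cc(OCOC)c2c1OC(C)(C)C=C2
F4 | step 11 | [3,5-bis(methoxymethoxy)-2-(3-methylbut-2-en-1-yl)phenyl][5,7-bis(methoxymethoxy)-2,2-dimethyl-2H-chromen-8-yl]methanol (racemic) | CC(C)=CCc1c(OCOC)cc(OCOC)cc1C(O)c1c(OCOC)cc(OCOC)c2c1OC(C)(C)C=C2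
F5 | step 2 | 2-iodobenzene-1,3,5-triol | Oc1cc(O)c(I)c(O)c1
F6 | step 8 | 1-(allyloxy)-3-bromo-5-(methoxymethoxy)benzene | C=CCOc1cc(Br)cc(OCOC)c1
F7 | step 8 | 2-allyl-3-bromo-5-(methoxymethoxy)phenol | C=CCc1c(O)cc(OCOC)cc1Br
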